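**Retrosynthetic overview**

1. The five methyl ethers are disconnected at C–O: target 10 comes from 5,6,3',4',5'-pentahydroxyflavone 9.
2. 9 comes from the 5,8-dihydroxyflavone 6 by skeletal isomerisation: the pyranone is opened at O1–C2 and reclosed through the former 5-oxygen. The strategy rests on ring A, where the carbonyl-bearing C4a is flanked by oxygens on C5 and C8a (O1) and C6 carries a third oxygen. This 1,2,4-trioxygenated ring is the same one a 5,8-dioxygenated flavone contains, closed through the other ortho oxygen.
3. 6 comes from the 5-hydroxyflavone 4 by C8–O formation para to the 5-hydroxyl.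
4. 4 comes from diketone 3 by O1–C2 closure; 3 comes from acetophenone 1 and aroyl chloride 2 by C2–C3 bond formation.
5. Ring order: rings A and B are bought; the pyranone ring C is closed in step 2, then opened and reclosed on the other oxygen in step 4.

Key step: step 4

Remark: the target has no stereocentre, so no stereocontrol is needed. Assumption: in step 4 ether cleavage and isomerisation run in one operation; intermediates 7 and 8 are drawn fully demethylated, although ring opening may begin before all three methyl groups are lost.

**Route**

Step 1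
Reactants: 1 2',6'-dihydroxyacetophenone; 2 3,4,5-trimethoxybenzoyl chloride
Product: 3 1-(2,6-dihydroxyphenyl)-3-(3,4,5-trimethoxyphenyl)propane-1,3-dione
Conditions: LiHMDS (4 equiv), THF, −78 → −10 °C; then 2 (1.0 equiv), −78 °C → rt; aq. HCl
Reagents that add atoms: none
Why: Crossed Claisen C-aroylation of a polylithiated o-hydroxyacetophenone: the bis(phenoxide) enolate reacts at its enolate carbon, giving directly the 1,3-diketone of a Baker–Venkataraman sequence, and the fourth equivalent of base deprotonates the diketone so that a second acylation is suppressed.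

Step 2
Reactants: 3 1-(2,6-dihydroxyphenyl)-3-(3,4,5-trimethoxyphenyl)propane-1,3-dione
Product: 4 5-hydroxy-2-(3,4,5-trimethoxyphenyl)-4H-chromen-4-one
Conditions: H2SO4 (cat.), AcOH, 95–100 °C
Reagents that add atoms: none
Why: Acid-catalysed cyclodehydration of an o-hydroxyaryl 1,3-diketone (closing stage of a Baker–Venkataraman flavone synthesis): the two ortho hydroxyls are equivalent, so only one flavone can form, and the aryl methyl ethers are stable to dilute sulfuric acid in acetic acid.

Step 3
Reactants: 4 5-hydroxy-2-(3,4,5-trimethoxyphenyl)-4H-chromen-4-one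
Product: 6 5,8-dihydroxy-2-(3,4,5-trimethoxyphenyl)-4H-chromen-4-one, via potassium 5-hydroxyflavon-8-yl sulfate 5 (not isolated)
Conditions: K2S2O8 (1.2 equiv), aq. KOH, pyridine, 10–20 °C, 24 h; acidify to pH 4–5 and remove unreacted 4; then HCl (ca. 2 M), Na2SO3, 90 °C
Reagents that add atoms: potassium persulfate, [K+].[K+].[O-]S(=O)(=O)OOS(=O)(=O)[O-]
Why: Elbs persulfate oxidation: the 5-phenoxide attacks the peroxide oxygen through its para carbon C8, the aryl sulfate 5 protects the new oxygen from further oxidation in base, and acid hydrolysis of the sulfate monoester releases the quinol; cold dilute alkali and brief hot dilute acid should leave the pyranone and the methyl ethers intact.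

Step 4
Reactants: 6 5,8-dihydroxy-2-(3,4,5-trimethoxyphenyl)-4H-chromen-4-one
Product: 9 5,6-dihydroxy-2-(3,4,5-trihydroxyphenyl)-4H-chromen-4-one, via 5,8,3',4',5'-pentahydroxyflavone 7 (not isolated), via ring-opened 1,3-diketone 8 (not isolated)
Conditions: 57% aq. HI, AcOH, reflux (ca. 125 °C), N2; then aq. NaHSO3
Reagents that add atoms: none
Why: Wessely–Moser rearrangement under Zeisel-type ether cleavage: iodide removes the three B-ring methyl groups by SN2 on the protonated ethers (giving 7), while protonation of C4=O turns the heterocycle into a 4-hydroxybenzopyrylium ion that takes up water at C2 and opens at O1–C2 to diketone 8. In 8 the acylated carbon C4a lies between two free hydroxyls, the former O1 and the former 5-OH; rotation about the C4a–C4 bond lets the former 5-oxygen add to the C2 carbonyl, and loss of water re-forms the pyranone with a new O1–C2 bond, so that the old O1 becomes the 5-OH and the old 8-OH becomes the 6-OH. The pyranone is closed by 6-exo-trig addition of the phenol oxygen to the aroyl carbonyl followed by dehydration, as in step 2, and no stereocentre is formed. The closest known reaction is the isomerisation of 5,8-dioxygenated flavones to 5,6-dihydroxyflavones during hydriodic acid demethylation. The step needs the reversible open/closed equilibrium to settle on the 5,6-isomer; the free 5- and 8-hydroxyls of 6 give both closure modes access to the same open form, and the 5,6-isomer is expected to be the sink because its 6-hydroxyl sits next to the chelated 5-hydroxyl and not beside the ring oxygen. The reducing medium should also keep the quinol and pyrogallol units from air oxidation.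

Step 5
Reactants: 9 5,6-dihydroxy-2-(3,4,5-trihydroxyphenyl)-4H-chromen-4-one
Product: 10 Cerosilin B, 5,6-dimethoxy-2-(3,4,5-trimethoxyphenyl)-4H-chromen-4-one
Conditions: Me2SO4 (excess), K2CO3, acetone, reflux, N2
Reagents that add atoms: dimethyl sulfate, COS(=O)(=O)OC
Why: Williamson O-methylation of five phenoxides; the hydrogen-bonded 5-hydroxyl reacts last and is driven by excess reagent and prolonged reflux, and exclusion of air protects the catechol and pyrogallol units until they are capped.

**Compound list**

1 | 2',6'-dihydroxyacetophenone | CC(=O)c1c(O)cccc1O | starting material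
2 | 3,4,5-trimethoxybenzoyl chloride | COc1cc(C(=O)Cl)cc(OC)c1OC | starting material
3 | 1-(2,6-dihydroxyphenyl)-3-(3,4,5-trimethoxyphenyl)propane-1,3-dione | O=C(CC(=O)c1cc(OC)c(OC)c(OC)c1)c1c(O)cccc1O | intermediate
4 | 5-hydroxy-2-(3,4,5-trimethoxyphenyl)-4H-chromen-4-one | COc1cc(-c2cc(=O)c3c(O)cccc3o2)cc(OC)c1OC | intermediate
5 | potassium 5-hydroxy-4-oxo-2-(3,4,5-trimethoxyphenyl)-4H-chromen-8-yl sulfate (not isolated) | COc1cc(-c2cc(=O)c3c(O)ccc(OS(=O)(=O)[O-])c3o2)cc(OC)c1OC.[K+] | intermediate
6 | 5,8-dihydroxy-2-(3,4,5-trimethoxyphenyl)-4H-chromen-4-one | COc1cc(-c2cc(=O)c3c(O)ccc(O)c3o2)cc(OC)c1OC | intermediate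
7 | 5,8-dihydroxy-2-(3,4,5-trihydroxyphenyl)-4H-chromen-4-one (not isolated) | O=c1cc(-c2cc(O)c(O)c(O)c2)oc2c(O)ccc(O)c12 | intermediate
8 | 1-(2,3,6-trihydroxyphenyl)-3-(3,4,5-trihydroxyphenyl)propane-1,3-dione (not isolated) | O=C(CC(=O)c1cc(O)c(O)c(O)c1)c1c(O)ccc(O)c1O | intermediate
9 | 5,6-dihydroxy-2-(3,4,5-trihydroxyphenyl)-4H-chromen-4-one | O=c1cc(-c2cc(O)c(O)c(O)c2)oc2ccc(O)c(O)c12 | intermediate
10 | Cerosilin B, 5,6-dimethoxy-2-(3,4,5-trimethoxyphenyl)-4H-chromen-4-one | COc1cc(-c2cc(=O)c3c(OC)c(OC)ccc3o2)cc(OC)c1OC | target

**Step count**

Total steps: 5. Longest linear sequence: 5 steps (1 → 3 → 4 → 6 → 9 → 10).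

**Steps most likely to fail**

Step 4. The acid equilibrium may stop at a mixture of the 5,8- and 5,6-isomers that is hard to separate, or the polyphenol may degrade during prolonged heating in hydriodic acid. The fallback builds the 5,6-dioxygenated ring A with fixed regiochemistry and needs no rearrangement. It sets out from 2 and comes back to the route at 10. Commercial 3,4-dimethoxyphenol F1 is protected with MOMCl and i-Pr2NEt in CH2Cl2 to give 4-(methoxymethoxy)-1,2-dimethoxybenzene F2. Directed ortho-metalation with n-BuLi in THF at 0 °C should lithiate the position between the OMOM and OMe groups, and quenching with N-methoxy-N-methylacetamide gives 1-[2,3-dimethoxy-6-(methoxymethoxy)phenyl]ethanone F3. Claisen aroylation (LiHMDS, 2.2 equiv, THF, −78 °C, then 2) gives 1-[2,3-dimethoxy-6-(methoxymethoxy)phenyl]-3-(3,4,5-trimethoxyphenyl)propane-1,3-dione F4. Heating F4 with catalytic H2SO4 in AcOH cleaves the acetal and cyclodehydrates the freed phenol onto the aroyl carbonyl, giving 10 directly.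

Step 3. The chelated, electron-poor phenoxide may convert poorly, attack may compete at the ortho carbon C6, hydroxide may open the pyranone during the long alkaline reaction, and the quinol may over-oxidise on work-up. The fallback brings all three ring-A oxygens in from the start and lets hydriodic acid do demethylation, ring closure and isomer selection together (Kostanecki-type demethylative flavone closure). It sets out from 2 and comes back to the route at 9, passing through 8. Commercial 1,2,4-trimethoxybenzene F5 is lithiated with n-BuLi in THF at the position between two methoxy groups and quenched with N-methoxy-N-methylacetamide to give 1-(2,3,6-trimethoxyphenyl)ethanone F6. Claisen aroylation (LiHMDS, 2.2 equiv, then 2) gives 1-(2,3,6-trimethoxyphenyl)-3-(3,4,5-trimethoxyphenyl)propane-1,3-dione F7. Refluxing F7 in 57% HI and AcOH should cleave all six methyl ethers to the open-chain hexahydroxy diketone 8, which closes under the same thermodynamic control as in step 4 to 9.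

Step 5. The pentaphenolate may oxidise in base before it is capped, and methylation may stall at the chelated 5-hydroxyl. The fallback relays through an air-stable, purifiable ester. It sets out from 9 and comes back to the route at 10. Acetylation (Ac2O, pyridine, rt) gives 4-oxo-2-(3,4,5-triacetoxyphenyl)-4H-chromene-5,6-diyl diacetate F8, which can be crystallised. Deacetylative methylation (Me2SO4, K2CO3, acetone–MeOH, reflux, N2) then releases each phenoxide slowly and methylates it at once, so the free polyphenolate is never present in quantity, and 10 results.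

**Further compounds**

F1 | step 4 | 3,4-dimethoxyphenol (purchased) | COc1ccc(O)cc1OC
F2 | step 4 | 4-(methoxymethoxy)-1,2-dimethoxybenzene | COCOc1ccc(OC)c(OC)c1
F3 | step 4 | 1-[2,3-dimethoxy-6-(methoxymethoxy)phenyl]ethanone | CC(=O)c1c(OCOC)ccc(OC)c1OC
F4 | step 4 | 1-[2,3-dimethoxy-6-(methoxymethoxy)phenyl]-3-(3,4,5-trimethoxyphenyl)propane-1,3-dione | COCOc1ccc(OC)c(OC)c1C(=O)CC(=O)c1cc(OC)c(OC)c(OC)c1
F5 | step 3 | 1,2,4-trimethoxybenzene (purchased) | COc1ccc(OC)c(OC)c1
F6 | step 3 | 1-(2,3,6-trimethoxyphenyl)ethanone | CC(=O)c1c(OC)ccc(OC)c1OC
F7 | step 3 | 1-(2,3,6-trimethoxyphenyl)-3-(3,4,5-trimethoxyphenyl)propane-1,3-dione | COc1cc(C(=O)CC(=O)c2c(OC)ccc(OC)c2OC)cc(OC)c1OC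
F8 | step 5 | 4-oxo-2-(3,4,5-triacetoxyphenyl)-4H-chromene-5,6-diyl diacetate | CC(=O)Oc1cc(-c2cc(=O)c3c(OC(C)=O)c(OC(C)=O)ccc3o2)cc(OC(C)=O)c1OC(C)=O
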